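**Retrosynthetic overview**
- The target is epigallocatechin‑3‑O‑gallate‑(4β→6)‑gallocatechin; the last operation is one hydrogenolysis of its tetradeca‑O‑benzyl ether carrying bromine at lower C8.
- The strategy rests on ring C of the upper, galloylated flavan: O1–C8a–C4a–C4 is read as a ring‑A ortho‑quinone methide and C2–C3 (carrying ring B and the gallate) as a (Z)‑enol gallate, so O1–C2 and C3–C4 are cut in one [4+2] step.
- Ring C is the only ring formed. The quinone methide precursor is an ortho‑hydroxybenzhydrol, made by joining C6 of ring D (aryl‑magnesium from 8‑bromo‑6‑iodo‑hexa‑O‑benzylgallocatechin) to the formyl carbon of 4,6‑bis(benzyloxy)salicylaldehyde.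
- The enol gallate comes from anti‑Markovnikov addition of tri‑O‑benzylgallic acid to 3,4,5‑tris(benzyloxy)phenylacetylene.

Key step: step 9

Assumption: flavan numbering is used (upper unit rings A, C, B; lower unit rings D, F, E); the facial sense of the phosphoric acid on this new substrate pair cannot be read from precedent, so the acid enantiomer that gives 16 is chosen by trial.

**Step 1**
Reactants: 1 (+)-gallocatechin
Product: 2 5,7,3',4',5'-penta-O-benzyl-(+)-gallocatechin (3-OH free; 2R,3S)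
Conditions: BnBr (5.5 equiv), K2CO3, DMF, 0 °C → rt, Ar
Reagents that add atoms: benzyl bromide, BrCc1ccccc1
Why: Williamson etherification with a weak base alkylates the five phenols only, leaves the secondary 3‑OH free and breaks no bond at C2 or C3, cold and oxygen‑free conditions limiting C‑benzylation and oxidation of the pyrogallol ring.

**Step 2**
Reactants: 2 5,7,3',4',5'-penta-O-benzyl-(+)-gallocatechin
Product: 3 3,5,7,3',4',5'-hexa-O-benzyl-(+)-gallocatechin
Conditions: NaH, BnBr, Bu4NI (cat.), DMF, 0 °C → rt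
Reagents that add atoms: benzyl bromide, BrCc1ccccc1
Why: Williamson etherification of the secondary alkoxide gives the 3‑O‑benzyl ether with retention, since no bond to C3 is broken.

**Step 3**
Reactants: 3 3,5,7,3',4',5'-hexa-O-benzyl-(+)-gallocatechin
Product: 4 8-bromo-3,5,7,3',4',5'-hexa-O-benzylgallocatechin
Conditions: NBS (1.0 equiv), CH2Cl2, −78 → 0 °C
Reagents that add atoms: N-bromosuccinimide, O=C1CCC(=O)N1Br
Why: Electrophilic aromatic bromination of the phloroglucinol‑type ring D should go to C8, the more accessible of its two free positions in 5,7‑di‑O‑benzylflavans, when one equivalent of NBS is used cold.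

**Step 4**
Reactants: 4 8-bromo-3,5,7,3',4',5'-hexa-O-benzylgallocatechin
Product: 5 8-bromo-6-iodo-3,5,7,3',4',5'-hexa-O-benzylgallocatechin
Conditions: NIS (1.2 equiv), TFA (cat.), MeCN/CH2Cl2, 0 °C → rt, dark
Reagents that add atoms: N-iodosuccinimide, O=C1CCC(=O)N1I
Why: Acid‑activated NIS iodinates the last free ring‑D position C6 (electrophilic aromatic substitution), which has three ortho/para oxygens and should react well ahead of the pyrogallol ring E.

**Step 5**
Reactants: 6 2,4,6-trihydroxybenzaldehyde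
Product: 7 4,6-bis(benzyloxy)-2-hydroxybenzaldehyde
Conditions: BnBr (2.05 equiv), K2CO3, DMF, 0 °C → rt
Reagents that add atoms: benzyl bromide, BrCc1ccccc1
Why: Williamson etherification under weak base takes the para hydroxyl and one ortho hydroxyl, while the second ortho hydroxyl, hydrogen‑bonded to the formyl group, should stay free at two equivalents of benzyl bromide.

**Step 6**
Reactants: 5 8-bromo-6-iodo-3,5,7,3',4',5'-hexa-O-benzylgallocatechin; 7 4,6-bis(benzyloxy)-2-hydroxybenzaldehyde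
Product: 10 [4,6-bis(benzyloxy)-2-hydroxyphenyl](8-bromo-hexa-O-benzylgallocatechin-6-yl)methanol (both carbinol epimers), via sodium phenoxide 8 (not isolated), via arylmagnesium chloride 9 (not isolated)
Conditions: 7, NaH, THF, 0 °C (gives 8); 5, iPrMgCl·LiCl, THF, −20 → 0 °C (gives 9); 9 added to 8 (1.5 equiv), −40 °C → rt; aq. NH4Cl; Et3N‑deactivated SiO2
Reagents that add atoms: none
Why: Iodine–magnesium exchange with iPrMgCl·LiCl is far faster at C–I than at C–Br, and the 2,6‑dialkoxyaryl Grignard then adds to the formyl group of the pre‑formed phenoxide (deprotonation beforehand keeps the phenol from quenching it); the carbinol centre forms without control, which is harmless because step 9 makes it planar.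

**Step 7**
Reactants: 11 3,4,5-tris(benzyloxy)benzaldehyde
Product: 12 1,2,3-tris(benzyloxy)-5-ethynylbenzene
Conditions: dimethyl (1-diazo-2-oxopropyl)phosphonate, K2CO3, MeOH/THF, rt
Reagents that add atoms: dimethyl (1-diazo-2-oxopropyl)phosphonate, CC(=O)C(=[N+]=[N-])P(=O)(OC)OC
Why: Ohira–Bestmann homologation turns the aldehyde into the terminal alkyne through the diazoalkene and 1,2‑hydride shift of the alkylidene carbene, under mild base that benzyl ethers tolerate.

**Step 8**
Reactants: 12 1,2,3-tris(benzyloxy)-5-ethynylbenzene; 13 3,4,5-tris(benzyloxy)benzoic acid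
Product: 14 (Z)-2-[3,4,5-tris(benzyloxy)phenyl]vinyl 3,4,5-tris(benzyloxy)benzoate
Conditions: [RuCl2(p-cymene)]2 (2 mol%), P(4-ClC6H4)3 (6 mol%), DMAP (8 mol%), PhMe, 60 °C
Reagents that add atoms: none
Why: Ruthenium‑catalysed anti‑Markovnikov hydro‑oxycarbonylation of a terminal alkyne, in which the carboxylate attacks the α‑carbon of a ruthenium vinylidene and protonolysis of the alkenyl–ruthenium bond should deliver the (Z)‑enol ester.

**Step 9**
Reactants: 10 [4,6-bis(benzyloxy)-2-hydroxyphenyl](8-bromo-hexa-O-benzylgallocatechin-6-yl)methanol; 14 (Z)-2-[3,4,5-tris(benzyloxy)phenyl]vinyl 3,4,5-tris(benzyloxy)benzoate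
Product: 16 tetradeca-O-benzyl ether of the target with bromine at lower C8 (upper unit 2R,3R; ring D at C4 on the β face and trans to the gallate), via ortho-quinone methide 15 (not isolated)
Conditions: 3,3'-bis(2,4,6-triisopropylphenyl)-1,1'-binaphthyl-2,2'-diyl hydrogen phosphate (10 mol%; enantiomer chosen for the 2R,3R upper unit), 14 (3 equiv), 5 Å MS, PhMe, 0 °C → rt, 10 added over 6 h
Reagents that add atoms: none
Why: Proposed new method: the phosphoric acid should ionise either carbinol epimer of 10 to the phosphate‑bound ortho‑quinone methide 15, whose methide carbon C4 is attacked by the oxygen‑bearing carbon of 14 while the ring‑B‑stabilised benzylic carbon closes onto the quinone methide oxygen, an asynchronous inverse‑demand [4+2]. The closest known reaction type is the hetero‑Diels–Alder of in situ ortho‑quinone methides with styrenes under chiral phosphoric acid or N‑triflylphosphoramide catalysis, and a β‑acyloxystyrene has not been used as the 2π partner. Ring C is closed by this intermolecular cycloaddition of the oxa‑diene O1=C8a–C4a=C4 with C2=C3, C3–C4 forming ahead of O1–C2. C2 and C3 should become cis because the addition is suprafacial on the Z alkene; C4 should become trans to C3 because the Z‑quinone methide (ring D syn to the carbonyl oxygen, pushed there by the 5‑benzyloxy group) takes the dienophile endo; the absolute sense is left to the confined chiral phosphate on the quinone methide oxygen, and the enantiopure lower unit makes a wrong‑face adduct a separable diastereomer. The step needs styrene‑type regiochemistry, which the weak donor power of the acyloxy group against the 3,4,5‑tribenzyloxyphenyl group should secure. It also needs cycloaddition to outrun Friedel–Crafts self‑condensation and enol ester hydrolysis, for which the bromine at lower C8, the excess of 14, slow addition of 10, the congestion of any hexa‑ortho‑substituted triarylmethane and the sieves are provided.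

**Step 10**
Reactants: 16 tetradeca-O-benzyl ether of the target with bromine at lower C8
Product: 17 epigallocatechin-3-O-gallate-(4β→6)-gallocatechin (CNP0271447.2)
Conditions: H2 (1 atm), Pd(OH)2/C, NaOAc, THF/MeOH/H2O, rt
Reagents that add atoms: none
Why: Hydrogenolysis over Pd(OH)2/C should cleave all fourteen benzyl ethers and the aryl C–Br bond in one operation, with acetate buffering the HBr so that the acid‑labile interflavan bond and the five stereocentres, none of which is touched, survive.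

**Compound list**
1 | (+)-gallocatechin (2R,3S) | Oc1cc(O)c2C[C@H](O)[C@@H](c3cc(O)c(O)c(O)c3)Oc2c1 | starting material
2 | 5,7,3',4',5'-penta-O-benzyl-(+)-gallocatechin | O(Cc1ccccc1)c1cc(OCc3ccccc3)c2C[C@H](O)[C@@H](c3cc(OCc4ccccc4)c(OCc4ccccc4)c(OCc4ccccc4)c3)Oc2c1 | intermediate
3 | 3,5,7,3',4',5'-hexa-O-benzyl-(+)-gallocatechin | O(Cc1ccccc1)c1cc(OCc3ccccc3)c2C[C@H](OCc3ccccc3)[C@@H](c3cc(OCc4ccccc4)c(OCc4ccccc4)c(OCc4ccccc4)c3)Oc2c1 | intermediate
4 | 8-bromo-3,5,7,3',4',5'-hexa-O-benzylgallocatechin | O(Cc1ccccc1)c1cc(OCc3ccccc3)c2C[C@H](OCc3ccccc3)[C@@H](c3cc(OCc4ccccc4)c(OCc4ccccc4)c(OCc4ccccc4)c3)Oc2c1Br | intermediate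
5 | 8-bromo-6-iodo-3,5,7,3',4',5'-hexa-O-benzylgallocatechin | O(Cc1ccccc1)c1c(I)c(OCc3ccccc3)c2C[C@H](OCc3ccccc3)[C@@H](c3cc(OCc4ccccc4)c(OCc4ccccc4)c(OCc4ccccc4)c3)Oc2c1Br | intermediate
6 | 2,4,6-trihydroxybenzaldehyde | O=Cc1c(O)cc(O)cc1O | starting material
7 | 4,6-bis(benzyloxy)-2-hydroxybenzaldehyde | O=Cc1c(O)cc(OCc2ccccc2)cc1OCc1ccccc1 | intermediate
8 | sodium 3,5-bis(benzyloxy)-2-formylphenolate | [Na+].[O-]c1cc(OCc2ccccc2)cc(OCc2ccccc2)c1C=O | intermediate (not isolated)
9 | (8-bromo-hexa-O-benzylgallocatechin-6-yl)magnesium chloride | O(Cc1ccccc1)c1c([Mg]Cl)c(OCc3ccccc3)c2C[C@H](OCc3ccccc3)[C@@H](c3cc(OCc4ccccc4)c(OCc4ccccc4)c(OCc4ccccc4)c3)Oc2c1Br | intermediate (not isolated)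
10 | [4,6-bis(benzyloxy)-2-hydroxyphenyl](8-bromo-hexa-O-benzylgallocatechin-6-yl)methanol, both carbinol epimers | OC(c2c(OCc4ccccc4)c(Br)c3c(c2OCc4ccccc4)C[C@H](OCc4ccccc4)[C@@H](c2cc(OCc4ccccc4)c(OCc4ccccc4)c(OCc4ccccc4)c2)O3)c2c(OCc4ccccc4)cc(OCc4ccccc4)cc2O | intermediate
11 | 3,4,5-tris(benzyloxy)benzaldehyde | O=Cc1cc(OCc2ccccc2)c(OCc2ccccc2)c(OCc2ccccc2)c1 | starting material
12 | 1,2,3-tris(benzyloxy)-5-ethynylbenzene | C#Cc1cc(OCc2ccccc2)c(OCc2ccccc2)c(OCc2ccccc2)c1 | intermediate
13 | 3,4,5-tris(benzyloxy)benzoic acid | OC(=O)c1cc(OCc2ccccc2)c(OCc2ccccc2)c(OCc2ccccc2)c1 | starting material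
14 | (Z)-2-[3,4,5-tris(benzyloxy)phenyl]vinyl 3,4,5-tris(benzyloxy)benzoate | O=C(O/C=C\c1cc(OCc4ccccc4)c(OCc4ccccc4)c(OCc4ccccc4)c1)c1cc(OCc4ccccc4)c(OCc4ccccc4)c(OCc4ccccc4)c1 | intermediate
15 | (Z)-ortho-quinone methide of ring A, 6-[(8-bromo-hexa-O-benzylgallocatechin-6-yl)methylidene]-3,5-bis(benzyloxy)cyclohexa-2,4-dien-1-one | O=C1C=C(OCc2ccccc2)C=C(OCc2ccccc2)/C1=C/c1c(OCc2ccccc2)c(Br)c2c(c1OCc1ccccc1)C[C@H](OCc1ccccc1)[C@@H](c1cc(OCc3ccccc3)c(OCc3ccccc3)c(OCc3ccccc3)c1)O2 | intermediate (not isolated)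
16 | tetradeca-O-benzyl ether of the target with bromine at lower C8 | O=C(O[C@@H]1[C@@H](c2c(OCc4ccccc4)c(Br)c3c(c2OCc4ccccc4)C[C@H](OCc4ccccc4)[C@@H](c2cc(OCc4ccccc4)c(OCc4ccccc4)c(OCc4ccccc4)c2)O3)c2c(OCc4ccccc4)cc(OCc4ccccc4)cc2O[C@@H]1c1cc(OCc4ccccc4)c(OCc4ccccc4)c(OCc4ccccc4)c1)c1cc(OCc4ccccc4)c(OCc4ccccc4)c(OCc4ccccc4)c1 | intermediate
17 | epigallocatechin-3-O-gallate-(4β→6)-gallocatechin | O=C(O[C@@H]1[C@@H](c2c(O)cc3c(c2O)C[C@H](O)[C@@H](c2cc(O)c(O)c(O)c2)O3)c2c(O)cc(O)cc2O[C@@H]1c1cc(O)c(O)c(O)c1)c1cc(O)c(O)c(O)c1 | target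

**Totals**
Total step count: 10. Longest linear sequence: 7 steps (steps 1, 2, 3, 4, 6, 9, 10).

**Steps most likely to fail**

Step 9. Capture of the strongly stabilised, tetra‑ortho‑substituted quinone methide by a weak 2π nucleophile may be slower than Friedel–Crafts self‑condensation through the free ring‑A positions or hydrolysis of the enol ester. The benzylic cation may rotate about C2–C3 before O1–C2 closes, eroding the 2,3‑cis relation. Regiochemistry may invert, and facial control by the phosphate may be poor. The fallback is the established Lewis‑acid interflavan coupling; it sets out from 4 and 13 and comes back at 17. Commercial (−)‑epigallocatechin is benzylated (BnBr, K2CO3, DMF) to 5,7,3',4',5'-penta-O-benzyl-(−)-epigallocatechin F1. NBS in CH2Cl2 at −78 °C caps C8 to give 8-bromo-penta-O-benzylepigallocatechin F2. DDQ with 2‑ethoxyethanol in CH2Cl2 oxidises C4 to 8-bromo-4β-(2-ethoxyethoxy)-penta-O-benzylepigallocatechin F3. TMSOTf in CH2Cl2 at −78 °C ionises F3, and the C4 cation is taken by C6 of 4 (threefold excess), anti to the 3‑hydroxyl, to give the 4β→6 dimer with a free upper 3‑hydroxyl and bromine at both C8 positions, F4. Steglich esterification of that single hydroxyl with 13 (DCC, DMAP, CH2Cl2) gives the 8‑bromo analogue of 16, F5. The conditions of step 10 then remove both bromines and all benzyl groups to give 17.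

Step 6. Iodine–magnesium exchange on the electron‑rich, doubly ortho‑substituted iodide may be incomplete. The hindered aryl Grignard may transfer a proton or add only sluggishly to the deactivated phenoxide aldehyde. The product may ionise on work‑up. The fallback masks the phenol; it sets out from 7 (with 5) and comes back at 10. TBSCl and imidazole in DMF convert 7 into 4,6-bis(benzyloxy)-2-(tert-butyldimethylsilyloxy)benzaldehyde F6, a neutral and more electrophilic aldehyde. Addition of 9, made from 5 as before, gives the silyl‑protected benzhydrol F7 (a silyl shift to the carbinol oxygen would be harmless). TBAF in THF at 0 °C then releases 10.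

Step 8. The Z geometry may erode, Markovnikov addition may compete, or the hindered electron‑rich acid may inhibit the catalyst. The fallback builds the C–O bond on a preformed Z alkene; it sets out from 12 (with 13) and comes back at 14. Rhodium‑catalysed trans‑hydroboration of 12 (pinacolborane, [Rh(cod)Cl]2, PiPr3, Et3N, cyclohexane) gives (Z)-2-[3,4,5-tris(benzyloxy)phenyl]vinylboronic acid pinacol ester F8. KHF2 in MeOH/H2O converts it into potassium (Z)-2-[3,4,5-tris(benzyloxy)phenyl]vinyltrifluoroborate F9. Copper‑catalysed oxidative coupling with 13 (CuBr, DMAP, 4 Å MS, O2, CH2Cl2) then forms 14 with retention of the alkene geometry.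

**Further compounds**
F1 | step 9 | 5,7,3',4',5'-penta-O-benzyl-(−)-epigallocatechin | O[C@@H]1Cc2c(OCc3ccccc3)cc(OCc3ccccc3)cc2O[C@@H]1c1cc(OCc2ccccc2)c(OCc2ccccc2)c(OCc2ccccc2)c1
F2 | step 9 | 8-bromo-5,7,3',4',5'-penta-O-benzylepigallocatechin | O[C@@H]1Cc2c(OCc3ccccc3)cc(OCc3ccccc3)c(Br)c2O[C@@H]1c1cc(OCc2ccccc2)c(OCc2ccccc2)c(OCc2ccccc2)c1
F3 | step 9 | 8-bromo-4β-(2-ethoxyethoxy)-5,7,3',4',5'-penta-O-benzylepigallocatechin | O[C@@H]1[C@@H](OCCOCC)c2c(OCc3ccccc3)cc(OCc3ccccc3)c(Br)c2O[C@@H]1c1cc(OCc2ccccc2)c(OCc2ccccc2)c(OCc2ccccc2)c1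
F4 | step 9 | 8-bromo-penta-O-benzylepigallocatechin-(4β→6)-8-bromo-hexa-O-benzylgallocatechin, upper 3-OH free | O[C@@H]1[C@@H](c2c(OCc4ccccc4)c(Br)c3c(c2OCc4ccccc4)C[C@H](OCc4ccccc4)[C@@H](c2cc(OCc4ccccc4)c(OCc4ccccc4)c(OCc4ccccc4)c2)O3)c2c(OCc4ccccc4)cc(OCc4ccccc4)c(Br)c2O[C@@H]1c1cc(OCc4ccccc4)c(OCc4ccccc4)c(OCc4ccccc4)c1
F5 | step 9 | 8-bromo analogue of 16 (bromine at C8 of both units) | O=C(O[C@@H]1[C@@H](c2c(OCc4ccccc4)c(Br)c3c(c2OCc4ccccc4)C[C@H](OCc4ccccc4)[C@@H](c2cc(OCc4ccccc4)c(OCc4ccccc4)c(OCc4ccccc4)c2)O3)c2c(OCc4ccccc4)cc(OCc4ccccc4)c(Br)c2O[C@@H]1c1cc(OCc4ccccc4)c(OCc4ccccc4)c(OCc4ccccc4)c1)c1cc(OCc4ccccc4)c(OCc4ccccc4)c(OCc4ccccc4)c1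
F6 | step 6 | 4,6-bis(benzyloxy)-2-(tert-butyldimethylsilyloxy)benzaldehyde | O=Cc1c(O[Si](C)(C)C(C)(C)C)cc(OCc2ccccc2)cc1OCc1ccccc1
F7 | step 6 | O-TBS ether (phenol oxygen) of benzhydrol 10, both carbinol epimers | OC(c2c(OCc4ccccc4)c(Br)c3c(c2OCc4ccccc4)C[C@H](OCc4ccccc4)[C@@H](c2cc(OCc4ccccc4)c(OCc4ccccc4)c(OCc4ccccc4)c2)O3)c2c(OCc4ccccc4)cc(OCc4ccccc4)cc2O[Si](C)(C)C(C)(C)C
F8 | step 8 | (Z)-2-[3,4,5-tris(benzyloxy)phenyl]vinylboronic acid pinacol ester | CC1(C)OB(/C=C\c2cc(OCc3ccccc3)c(OCc3ccccc3)c(OCc3ccccc3)c2)OC1(C)C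
F9 | step 8 | potassium (Z)-2-[3,4,5-tris(benzyloxy)phenyl]vinyltrifluoroborate | [K+].F[B-](F)(F)/C=C\c1cc(OCc2ccccc2)c(OCc2ccccc2)c(OCc2ccccc2)c1
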